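The route cuts both bonds that flank the two-carbon bridge C1'–C2'. These are C4–C1', which ties the bridge to the pyran ring of the cyclopenta[c]pyran, and C2'–C3', which ties it to the E-trisubstituted alkene. Both neighbours (C4, C3') are sp2 carbons and C2' bears oxygen, so the bridge is a masked vinylboron unit. One palladium-catalysed conjunctive coupling joins a formyl-free cyclopenta[c]pyran-4-yl triflate, vinyl-B(pin) and an (E)-alkenyllithium. It makes both bonds and sets C2' as a C–B bond, later turned into C–O with retention. The triflate is the enol derivative of a bicyclic 4-ketone built on 6-(dimethylamino)fulvene. Acetylation and C7 formylation finish the synthesis.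

Key step: step 6

Numbering: core C1, O2, C3, C4, C4a, C5, C6, C7, C7a; side chain C1' (CH2 on C4) to C9'.

Assumption: both mirror-image forms of the ferrocenyl diphosphine are sold. The form meant is the one that places palladium on the Re face of C2' of the bound vinyl group (C1' > B > H). This is to be confirmed in a pilot run by Mosher ester analysis of the derived alcohol.

Step 1
Reactants: 1 6-(dimethylamino)fulvene; 2 acetoxyacetyl chloride
Product: 3 2-(acetoxyacetyl)-6-(dimethylamino)fulvene (acyl group on the ring carbon next to the one that carries the exocyclic CH–NMe2; exocyclic C=C configurationally labile)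
Conditions: 2,6-lutidine (1.2 equiv), CH2Cl2, −40 °C to 0 °C, argon
Reagents that add atoms: none
Why: Electrophilic acylation of a 6-aminofulvene (the acyl analogue of its Vilsmeier formylation): the nitrogen lone pair loads the five-membered ring, attack through C2 next to the exocyclic carbon gives a fully conjugated iminium ion that lutidine deprotonates, the heteroatom is a tertiary amine rather than a fulvenolate oxygen so the acyl chloride cannot end up on it, and the first acyl group switches off a second acylation.

Step 2
Reactants: 3 2-(acetoxyacetyl)-6-(dimethylamino)fulvene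
Product: 5 cyclopenta[c]pyran-4(3H)-one, via hydroxyacetyl aminofulvene 4 (not isolated)
Conditions: HCl (2 equiv, 1.25 M in MeOH), MeOH, 0 °C to 40 °C
Reagents that add atoms: none
Why: Acid-catalysed methanolysis of the acetate frees the primary alcohol of 4, which adds 6-endo-trig to the aminomethylidene carbon of the O-protonated vinylogous amide and expels dimethylamine, the same addition–elimination that closes chromones from o-hydroxyaryl enaminones, and holding the amine as its hydrochloride keeps it from re-opening the new C1–O2 enol ether.

Step 3
Reactants: 5 cyclopenta[c]pyran-4(3H)-one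
Product: 7 cyclopenta[c]pyran-4-yl trifluoromethanesulfonate, via potassium cyclopenta[c]pyran-4-olate 6 (not isolated)
Conditions: KN(SiMe3)2, THF, −78 °C; then PhNTf2, −78 °C to 0 °C; kept under argon and used promptly
Reagents that add atoms: N-phenylbis(trifluoromethanesulfonimide) O=S(=O)(N(c1ccccc1)S(=O)(=O)C(F)(F)F)C(F)(F)F
Why: Enol triflate formation: C3–H of 5 is unusually acidic because its loss creates the 10π-electron cyclopenta[c]pyran system, the hard oxygen of the olate attacks sulfur of the mild triflyl donor, and avoiding Tf2O spares the nucleophilic carbons C5 and C7.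

Step 4
Reactants: 8 5-bromo-2-methylpent-2-ene; 9 lithium acetylide–ethylenediamine complex
Product: 10 6-methylhept-5-en-1-yne
Conditions: DMSO, 10 °C to rt
Reagents that add atoms: none
Why: SN2 alkylation of an acetylide with a primary bromide in a dipolar aprotic solvent, where substitution should outrun E2 loss of HBr and the trisubstituted alkene is a spectator.

Step 5
Reactants: 10 6-methylhept-5-en-1-yne
Product: 12 (E)-1-iodo-2,6-dimethylhepta-1,5-diene, via (E)-alkenyldimethylalane 11 (not isolated)
Conditions: AlMe3 (2 equiv), Cp2ZrCl2 (0.2 equiv), CH2Cl2, 0 °C to rt; then I2, THF, −30 °C to 0 °C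
Reagents that add atoms: trimethylaluminium C[Al](C)C; iodine II
Why: Negishi zirconium-catalysed carboalumination adds methyl and aluminium syn across the terminal alkyne with the metal on the terminal carbon, and iodinolysis of the C–Al bond with retention fixes the E geometry of the future C3'=C4' bond, the trisubstituted alkene being inert.

Step 6
Reactants: 12 (E)-1-iodo-2,6-dimethylhepta-1,5-diene; 13 vinylboronic acid pinacol ester; 7 cyclopenta[c]pyran-4-yl trifluoromethanesulfonate
Product: 16 2-[(2S,3E)-1-(cyclopenta[c]pyran-4-yl)-4,8-dimethylnona-3,7-dien-2-yl]-4,4,5,5-tetramethyl-1,3,2-dioxaborolane, via (E)-2,6-dimethylhepta-1,5-dienyllithium 14 (not isolated), via lithium alkenyl(vinyl)borate 15 (not isolated)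
Conditions: 12 (1.2 equiv), t-BuLi (2.4 equiv), Et2O, −78 °C; 13 (1.2 equiv), −78 °C to rt; evaporate, THF, KOTf (2 equiv); 7 (1.0 equiv), Pd(OAc)2 (3 mol %), 1,1'-bis[bis(3,5-dimethylphenyl)phosphino]-2,2'-bis[α-(dimethylamino)benzyl]ferrocene (MandyPhos type, 3.6 mol %), 60 °C, argon; short filtration, crude product taken on at once
Reagents that add atoms: none
Why: Lithium–iodine exchange (retention of the E geometry) and addition of 14 to the empty orbital of 13 give the four-coordinate borate 15, and KOTf removes the iodide as insoluble KI so that halide does not block the catalyst. Pd(OAc)2, a divalent palladium salt, is reduced in the flask to zerovalent palladium, which inserts into the C4–O bond of 7; since triflate does not bind, a cationic C4–palladium species results that coordinates the unsubstituted vinyl group of 15, the alkenyl group then moves from boron to C2' anti to the metal while C1' becomes bonded to palladium (1,2-metallate shift), and reductive elimination joins C4 to C1'. The closest known reaction type is the enantioselective conjunctive cross-coupling of bis(alkenyl)borates with aryl and alkenyl triflates, and no ring is closed. C2' is controlled by the chiral diphosphine alone: it decides which face of the vinyl group palladium holds, the anti shift then delivers C3' to the Si face of C2', and the migrating carbon keeps its alkene geometry. The step needs the vinyl group rather than the C3'=C4' unit to be activated, and the metallate shift to outrun direct boron-to-palladium transfer; the first is secured by the two alkyl groups on C4', which keep that alkene (and the remote C7'=C8' alkene) away from the crowded metal, the second by the halide-free cationic palladium and the wide-bite-angle ligand. C7 is left unsubstituted here, since an aldehyde on the core would be allylated by a boronate such as 16 at 60 °C.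

Step 7
Reactants: 16 (S,E)-allylic pinacol boronate
Product: 17 (2S,3E)-1-(cyclopenta[c]pyran-4-yl)-4,8-dimethylnona-3,7-dien-2-ol
Conditions: NaBO3·4H2O (4 equiv), THF–H2O (1:1), 0 °C to rt
Reagents that add atoms: sodium perborate [Na+].[Na+].O[B-]1(O)OO[B-](O)(O)OO1
Why: Stereospecific boronate oxidation: the peroxo anion adds to boron and C2' migrates from boron to oxygen with retention, so (S)-16 gives (S)-17, the mild, nucleophilic and nearly neutral perborate should spare both alkenes and the electron-rich core, and working on the crude boronate leaves no time for a 1,3-boron shift.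

Step 8
Reactants: 17 (S,E)-allylic alcohol
Product: 18 (2S,3E)-1-(cyclopenta[c]pyran-4-yl)-4,8-dimethylnona-3,7-dien-2-yl acetate
Conditions: Ac2O, Et3N, DMAP (cat.), CH2Cl2, 0 °C to rt
Reagents that add atoms: acetic anhydride CC(=O)OC(C)=O
Why: DMAP-catalysed acyl transfer to the secondary alcohol under basic conditions, which never breaks the C2'–O bond and so keeps the configuration, and which is too weakly electrophilic to acylate the ring carbons.

Step 9
Reactants: 18 (S,E)-allylic acetate
Product: 20 (2S,3E)-1-(7-formylcyclopenta[c]pyran-4-yl)-4,8-dimethylnona-3,7-dien-2-yl acetate, via C7 iminium dichlorophosphate 19 (not isolated)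
Conditions: POCl3 (1.1 equiv), DMF, 0 °C; then aq. NaOAc, 0 °C to rt
Reagents that add atoms: N,N-dimethylformamide CN(C)C=O; water O
Why: Vilsmeier–Haack formylation of a pseudoazulene whose five-membered ring is about as nucleophilic as that of azulene: attack at C7 gives a pyrylium-type σ-complex in which the remaining C5=C6 bond is conjugated through C4a, the carbon γ to O2, whereas C5 is electronically less favourable and is shielded by the peri side chain on C4, and the isolated alkenes and the acetate should not react at 0 °C before buffered hydrolysis of 19.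

Compound list
1 | 6-(dimethylamino)fulvene | CN(C)C=C1C=CC=C1 | starting material
2 | acetoxyacetyl chloride | CC(=O)OCC(Cl)=O | starting material
3 | 2-(acetoxyacetyl)-6-(dimethylamino)fulvene | CN(C)C=C1C=CC=C1C(=O)COC(C)=O | intermediate
4 | 2-(hydroxyacetyl)-6-(dimethylamino)fulvene | CN(C)C=C1C=CC=C1C(=O)CO | intermediate
5 | cyclopenta[c]pyran-4(3H)-one | O=C1COC=C2C=CC=C12 | intermediate
6 | potassium cyclopenta[c]pyran-4-olate | [K+].[O-]c1cocc2cccc1-2 | intermediate
7 | cyclopenta[c]pyran-4-yl trifluoromethanesulfonate | O=S(=O)(Oc1cocc2cccc1-2)C(F)(F)F | intermediate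
8 | 5-bromo-2-methylpent-2-ene | CC(C)=CCCBr | starting material
9 | lithium acetylide–ethylenediamine complex | [Li]C#C.NCCN | starting material
10 | 6-methylhept-5-en-1-yne | C#CCCC=C(C)C | intermediate
11 | (E)-(2,6-dimethylhepta-1,5-dienyl)dimethylalane | C[Al](C)/C=C(\C)CCC=C(C)C | intermediate
12 | (E)-1-iodo-2,6-dimethylhepta-1,5-diene | I/C=C(\C)CCC=C(C)C | intermediate
13 | vinylboronic acid pinacol ester | C=CB1OC(C)(C)C(C)(C)O1 | starting material
14 | (E)-2,6-dimethylhepta-1,5-dienyllithium | [Li]/C=C(\C)CCC=C(C)C | intermediate
15 | lithium [(E)-2,6-dimethylhepta-1,5-dienyl](vinyl)(pinacolato)borate | [Li+].C=C[B-]1(/C=C(\C)CCC=C(C)C)OC(C)(C)C(C)(C)O1 | intermediate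
16 | 2-[(2S,3E)-1-(cyclopenta[c]pyran-4-yl)-4,8-dimethylnona-3,7-dien-2-yl]-4,4,5,5-tetramethyl-1,3,2-dioxaborolane | CC1(C)OB(OC1(C)C)[C@H](/C=C(\C)CCC=C(C)C)Cc1cocc2cccc1-2 | intermediate
17 | (2S,3E)-1-(cyclopenta[c]pyran-4-yl)-4,8-dimethylnona-3,7-dien-2-ol | O[C@H](/C=C(\C)CCC=C(C)C)Cc1cocc2cccc1-2 | intermediate
18 | (2S,3E)-1-(cyclopenta[c]pyran-4-yl)-4,8-dimethylnona-3,7-dien-2-yl acetate | CC(=O)O[C@H](/C=C(\C)CCC=C(C)C)Cc1cocc2cccc1-2 | intermediate
19 | C7 (dimethyliminio)methyl derivative of 18, dichlorophosphate salt | CC(=O)O[C@H](/C=C(\C)CCC=C(C)C)Cc1cocc2c(C=[N+](C)C)ccc1-2.[O-]P(=O)(Cl)Cl | intermediate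
20 | (2S,3E)-1-(7-formylcyclopenta[c]pyran-4-yl)-4,8-dimethylnona-3,7-dien-2-yl acetate | CC(=O)O[C@H](/C=C(\C)CCC=C(C)C)Cc1cocc2c(C=O)ccc1-2 | target

Total step count: 9. Longest linear sequence: 7 steps (1, 2, 3, 6, 7, 8, 9). The side-chain branch (4, 5) joins at step 6.

Steps most likely to fail

Step 6. Traces of iodide or the electron-rich core may slow the cationic pathway. Plain boron-to-palladium transfer of a vinyl or alkenyl group, β-hydride loss, or thermal decay of the triflate could then take over. The facial selectivity may also be poor.
The fallback sets out from 7 and returns at 17. It makes the two bonds one after the other and sets C2' by reduction.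
- Palladium-catalysed arylation of the Reformatsky reagent BrZnCH2CO2Et with 7 (Pd2(dba)3, XPhos, THF) should give ethyl (cyclopenta[c]pyran-4-yl)acetate F1.
- MeNH(OMe)·HCl and i-PrMgCl should convert it into the Weinreb amide 2-(cyclopenta[c]pyran-4-yl)-N-methoxy-N-methylacetamide F2.
- Alkenyllithium 14 should add once to give (E)-1-(cyclopenta[c]pyran-4-yl)-4,8-dimethylnona-3,7-dien-2-one F3.
- Corey–Bakshi–Shibata reduction with the (R)-B-methyl oxazaborolidine and catecholborane, the alkenyl arm acting as the larger group, should give 17.

Step 3. The ambident olate may be sulfonylated on C5 or C7. The triflate carries no acceptor group and may polymerise or oxidise in air during isolation.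
The fallback sets out from 5 and returns at 17. It uses the ketone itself as the electrophile.
- Reformatsky addition of the weakly basic BrZnCH2CO2Et to C4 should give racemic ethyl (4-hydroxy-3,4-dihydrocyclopenta[c]pyran-4-yl)acetate F4.
- Dehydration with catalytic TsOH, driven by formation of the 10π system, should give the ester F1.
- F1 is carried through F2 and F3 to 17 as described for step 6.

Step 9. The secondary allylic acetate may ionise, HCl may add to the trisubstituted alkenes in the chlorophosphate medium, or attack at C5 may compete.
The fallback sets out from 17 and returns at 20. It carries the oxygen through the formylation as a bulky, poorly leaving silyl ether and installs the acetate last.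
- TBSCl and imidazole should give the (S,E)-tert-butyldimethylsilyl ether F5.
- POCl3/DMF should give its C7 iminium salt F6.
- Buffered hydrolysis should give the 7-formyl silyl ether F7.
- Bu4NF buffered with AcOH should free the 7-formyl alcohol F8.
- Ac2O, Et3N and DMAP should give 20.

Further compounds
F1 | step 6 | ethyl (cyclopenta[c]pyran-4-yl)acetate | CCOC(=O)Cc1cocc2cccc1-2
F2 | step 6 | 2-(cyclopenta[c]pyran-4-yl)-N-methoxy-N-methylacetamide | CON(C)C(=O)Cc1cocc2cccc1-2
F3 | step 6 | (E)-1-(cyclopenta[c]pyran-4-yl)-4,8-dimethylnona-3,7-dien-2-one | O=C(/C=C(\C)CCC=C(C)C)Cc1cocc2cccc1-2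
F4 | step 3 | ethyl (4-hydroxy-3,4-dihydrocyclopenta[c]pyran-4-yl)acetate (racemic) | CCOC(=O)CC1(O)COC=C2C=CC=C12
F5 | step 9 | tert-butyl{[(2S,3E)-1-(cyclopenta[c]pyran-4-yl)-4,8-dimethylnona-3,7-dien-2-yl]oxy}dimethylsilane | CC(C)(C)[Si](C)(C)O[C@H](/C=C(\C)CCC=C(C)C)Cc1cocc2cccc1-2
F6 | step 9 | C7 (dimethyliminio)methyl derivative of F5, dichlorophosphate salt | CC(C)(C)[Si](C)(C)O[C@H](/C=C(\C)CCC=C(C)C)Cc1cocc2c(C=[N+](C)C)ccc1-2.[O-]P(=O)(Cl)Cl
F7 | step 9 | 4-[(2S,3E)-2-(tert-butyldimethylsilyloxy)-4,8-dimethylnona-3,7-dienyl]cyclopenta[c]pyran-7-carbaldehyde | CC(C)(C)[Si](C)(C)O[C@H](/C=C(\C)CCC=C(C)C)Cc1cocc2c(C=O)ccc1-2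
F8 | step 9 | 4-[(2S,3E)-2-hydroxy-4,8-dimethylnona-3,7-dienyl]cyclopenta[c]pyran-7-carbaldehyde | O[C@H](/C=C(\C)CCC=C(C)C)Cc1cocc2c(C=O)ccc1-2
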